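**Plan**
- Retrosynthesis: the side-chain carbinol C–H is cut first (back to a ketone), then the C2'–C3' bond of the side chain (methyl ketone enolate plus allylic bromide). In the lactone, the C5–C4 and C3–C2 bonds are cut together, as a formal (3+2) union of a C5–O1–C2 unit with a two-carbon acceptor. The bromide is cut at its furylmethyl–geranyl bond.
- Enabling feature: the lactone oxygen O1 on the quaternary C5 and the hydroxyl oxygen on the neighbouring exocyclic carbon C1' form a 1,2-diol. Both oxygens and C2 can therefore be stored in a five-membered cyclic carbonate (1,3-dioxolan-2-one ring) made from a propargylic alcohol and CO2. Its ring carbon becomes a tertiary radical (future C5), its carbonyl carbon becomes lactone C2, and the acyl transfer releases the C1' hydroxyl.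
- Forward order: carbonate ring, then lactone ring (radical–polar crossover annulation with phenyl vinyl sulfone, the sulfone being removed afterwards), then oxidation to the methyl ketone, chain attachment by enolate allylation, and finally the carbinol by reduction.
- Stereochemistry: C5 (S) by 1,2-induction from the stereocentre of (S)-but-3-yn-2-ol (addition anti to its methyl group on the carbonate ring); this relay centre is then oxidized away. C1' (R) comes from CBS reagent control. Both E alkenes come from geranyl chloride and the E-selective SeO2 oxidation.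

Key step: step 2

Remark: all five starting materials are taken as commercially available; the sulfonyl-bearing carbon formed in the key step is not a stereocentre of the target and is left undefined.

**Route**

Step 1
Reactants: 1 (S)-but-3-yn-2-ol; 2 carbon dioxide
Product: 3 (4S)-4-methyl-5-methylidene-1,3-dioxolan-2-one
Conditions: Ag2CO3 (cat.), PPh3 (cat.), CO2 (1 MPa), MeCN, 25 °C
Reagents that add atoms: none
Why: Silver-catalysed carboxylative cyclization of a propargylic alcohol (the alkyl carbonate formed from the alkoxide and CO2 closes 5-exo-dig on the silver-activated alkyne); the stereocentre is not touched and the internal alkyne carbon becomes the future quaternary carbon.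

Step 2
Reactants: 3 (4S)-4-methyl-5-methylidene-1,3-dioxolan-2-one; 4 phenyl vinyl sulfone
Product: 7 (5S)-5-[(1S)-1-hydroxyethyl]-5-methyl-3-(phenylsulfonyl)dihydrofuran-2(3H)-one, via tertiary carbonate radical 5 (not isolated), via sulfonyl carbanion 6 (not isolated)
Conditions: Fe(acac)3 (0.3 equiv), Ph(iPrO)SiH2 (2 equiv), 4 (3 equiv), THF (degassed, no alcohol), 40 °C; then aq. NH4Cl
Reagents that add atoms: none
Why: Proposed new method: the iron hydride formed from Fe(acac)3 and the silane transfers a hydrogen atom to the exocyclic CH2 of 3, which creates the methyl group and the tertiary α-carbonyloxy radical 5; 5 adds to the CH2 terminus of 4 (first C–C bond), the sulfonyl-stabilized radical is reduced by divalent iron to carbanion 6, and 6 attacks the carbonate carbonyl (second C–C bond) to give a 2,7-dioxabicyclo[2.2.1]heptane alkoxide that collapses by loss of the secondary alkoxide. The closest known reaction types are the iron-hydride reductive coupling of oxygen-substituted donor alkenes with vinyl sulfones and the hydrogen-atom-transfer-initiated Giese–aldol radical–polar crossover annulation; new is the capture of the post-Giese carbanion by a carbonate, a Dieckmann-type acyl transfer. The lactone ring closes 5-exo-trig at the carbonate carbonyl, and the strain of the bicyclic intermediate together with the irreversible deprotonation of the α-sulfonyl lactone should drive the opening to the five-membered lactone and not to the six-membered isomer. The new quaternary centre (5S) is set by 1,2-induction, the planar radical 5 being attacked on the ring face anti to the methyl group at the neighbouring (S) carbon; the sulfonyl-bearing carbon is uncontrolled, so 7 is a mixture of C3 epimers that is erased in step 3. The step needs acyl transfer to outrun protonation of 6 and Giese addition to outrun reduction of 5, which the aprotic medium, the excess of 4 and the nucleophilic character of the α-oxygenated radical should secure.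

Step 3
Reactants: 7 (5S)-5-[(1S)-1-hydroxyethyl]-5-methyl-3-(phenylsulfonyl)dihydrofuran-2(3H)-one
Product: 8 (5S)-5-[(1S)-1-hydroxyethyl]-5-methyldihydrofuran-2(3H)-one
Conditions: SmI2 (3 equiv), THF–MeOH, −78 °C
Reagents that add atoms: none
Why: Reductive desulfonylation of an α-sulfonyl ester by electron transfer from divalent samarium (samarium enolate, protonated by MeOH) removes the activating group and the uncontrolled centre; the C5 epimer from minor syn addition in step 2 is a diastereomer of 8 and should be separated here.

Step 4
Reactants: 8 (5S)-5-[(1S)-1-hydroxyethyl]-5-methyldihydrofuran-2(3H)-one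
Product: 9 (5S)-5-acetyl-5-methyldihydrofuran-2(3H)-one
Conditions: Dess–Martin periodinane, CH2Cl2, 0 °C to rt
Reagents that add atoms: none
Why: Dess–Martin oxidation of the secondary alcohol erases the relay stereocentre after it has set C5 and turns the methyl group into the only enolizable ketone position; C5 is quaternary and cannot epimerize.

Step 5
Reactants: 10 furan-3-ylmethanol
Product: 11 3-(chloromethyl)furan
Conditions: SOCl2, pyridine, Et2O, 0 °C
Reagents that add atoms: thionyl chloride, O=S(Cl)Cl
Why: Chlorodehydroxylation of a primary alcohol through the chlorosulfite, with pyridine buffering the acid-sensitive furan.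

Step 6
Reactants: 11 3-(chloromethyl)furan; 12 geranyl chloride [(2E)-1-chloro-3,7-dimethylocta-2,6-diene]
Product: 14 dendrolasin [3-[(3E)-4,8-dimethylnona-3,7-dien-1-yl]furan], via (furan-3-ylmethyl)magnesium chloride 13 (not isolated)
Conditions: Mg turnings, THF, 0 °C to rt; then 12, Li2CuCl4 (cat.), THF, −10 to 0 °C
Reagents that add atoms: none
Why: Grignard formation and Li2CuCl4-catalysed (Kochi-type) coupling with the primary allylic chloride should occur at the unsubstituted allyl terminus with retention of the E alkene.

Step 7
Reactants: 14 dendrolasin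
Product: 15 (2E,6E)-9-(furan-3-yl)-2,6-dimethylnona-2,6-dien-1-ol
Conditions: SeO2 (cat.), t-BuOOH, salicylic acid (cat.), CH2Cl2, 0 °C to rt
Reagents that add atoms: selenium dioxide, O=[Se]=O (catalytic oxygen carrier); tert-butyl hydroperoxide, CC(C)(C)OO (terminal oxidant)
Why: Riley allylic oxidation (ene reaction then [2,3]-shift) should select the E methyl group of the terminal, more electron-rich trisubstituted alkene and give the E allylic alcohol.

Step 8
Reactants: 15 (2E,6E)-9-(furan-3-yl)-2,6-dimethylnona-2,6-dien-1-ol
Product: 16 3-[(3E,7E)-9-bromo-4,8-dimethylnona-3,7-dien-1-yl]furan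
Conditions: CBr4, PPh3, CH2Cl2, 0 °C
Reagents that add atoms: carbon tetrabromide, BrC(Br)(Br)Br
Why: Appel reaction; direct displacement at the primary allylic carbon under neutral conditions should keep the E geometry and spare the furan.

Step 9
Reactants: 9 (5S)-5-acetyl-5-methyldihydrofuran-2(3H)-one; 16 3-[(3E,7E)-9-bromo-4,8-dimethylnona-3,7-dien-1-yl]furan
Product: 18 (5S)-5-[(4E,8E)-11-(furan-3-yl)-4,8-dimethylundeca-4,8-dienoyl]-5-methyldihydrofuran-2(3H)-one, via lithium enolate 17 (not isolated)
Conditions: LDA (LiN(iPr)2, 1.05 equiv), THF, −78 °C; then 16, DMPU, −78 to −30 °C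
Reagents that add atoms: none
Why: Kinetic deprotonation of the methyl ketone (more acidic than the lactone CH2) and C-alkylation of the lithium enolate by the allylic bromide; attack of the enolate carbon on the lactone carbonyl would be a disfavoured 5-(enolendo)-exo-trig closure.

Step 10
Reactants: 18 (5S)-5-[(4E,8E)-11-(furan-3-yl)-4,8-dimethylundeca-4,8-dienoyl]-5-methyldihydrofuran-2(3H)-one
Product: 19 (5S)-5-[(1R,4E,8E)-11-(furan-3-yl)-1-hydroxy-4,8-dimethylundeca-4,8-dien-1-yl]-5-methyldihydrofuran-2(3H)-one
Conditions: (S)-2-methyl-CBS-oxazaborolidine (0.5 equiv), catecholborane, toluene, −78 to −40 °C; then MeOH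
Reagents that add atoms: none
Why: Corey–Bakshi–Shibata reduction, in which the (S)-oxazaborolidine distinguishes the quaternary C5 substituent (large) from the CH2 chain (small) and should give the (R)-carbinol under reagent control; catecholborane at low temperature should leave the lactone, the alkenes and the furan untouched.

**Compound list**
1 | (S)-but-3-yn-2-ol | C[C@H](O)C#C | starting material
2 | carbon dioxide | O=C=O | starting material
3 | (4S)-4-methyl-5-methylidene-1,3-dioxolan-2-one | C=C1OC(=O)O[C@H]1C | intermediate
4 | phenyl vinyl sulfone | C=CS(=O)(=O)c1ccccc1 | starting material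
5 | (5S)-4,5-dimethyl-2-oxo-1,3-dioxolan-4-yl radical | C[C]1OC(=O)O[C@H]1C | intermediate (not isolated)
6 | carbanion of (4S,5S)-4,5-dimethyl-4-[2-(phenylsulfonyl)ethyl]-1,3-dioxolan-2-one, charge at the sulfonyl-bearing carbon | C[C@@H]1OC(=O)O[C@@]1(C)C[CH-]S(=O)(=O)c1ccccc1 | intermediate (not isolated)
7 | (5S)-5-[(1S)-1-hydroxyethyl]-5-methyl-3-(phenylsulfonyl)dihydrofuran-2(3H)-one (C3 epimers) | C[C@H](O)[C@]1(C)CC(S(=O)(=O)c2ccccc2)C(=O)O1 | intermediate
8 | (5S)-5-[(1S)-1-hydroxyethyl]-5-methyldihydrofuran-2(3H)-one | C[C@H](O)[C@]1(C)CCC(=O)O1 | intermediate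
9 | (5S)-5-acetyl-5-methyldihydrofuran-2(3H)-one | CC(=O)[C@]1(C)CCC(=O)O1 | intermediate
10 | furan-3-ylmethanol | OCc1ccoc1 | starting material
11 | 3-(chloromethyl)furan | ClCc1ccoc1 | intermediate
12 | geranyl chloride, (2E)-1-chloro-3,7-dimethylocta-2,6-diene | CC(C)=CCC/C(C)=C/CCl | starting material
13 | (furan-3-ylmethyl)magnesium chloride | Cl[Mg]Cc1ccoc1 | intermediate (not isolated)
14 | dendrolasin, 3-[(3E)-4,8-dimethylnona-3,7-dien-1-yl]furan | CC(C)=CCC/C(C)=C/CCc1ccoc1 | intermediate
15 | (2E,6E)-9-(furan-3-yl)-2,6-dimethylnona-2,6-dien-1-ol | OC/C(C)=C/CC/C(C)=C/CCc1ccoc1 | intermediate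
16 | 3-[(3E,7E)-9-bromo-4,8-dimethylnona-3,7-dien-1-yl]furan | BrC/C(C)=C/CC/C(C)=C/CCc1ccoc1 | intermediate
17 | lithium enolate of 9, lithium 1-[(2S)-2-methyl-5-oxooxolan-2-yl]ethen-1-olate | C=C(O[Li])[C@]1(C)CCC(=O)O1 | intermediate (not isolated)
18 | (5S)-5-[(4E,8E)-11-(furan-3-yl)-4,8-dimethylundeca-4,8-dienoyl]-5-methyldihydrofuran-2(3H)-one | C/C(=C\CCc1ccoc1)CC/C=C(\C)CCC(=O)[C@]1(C)CCC(=O)O1 | intermediate
19 | (5S)-5-[(1R,4E,8E)-11-(furan-3-yl)-1-hydroxy-4,8-dimethylundeca-4,8-dien-1-yl]-5-methyldihydrofuran-2(3H)-one | C/C(=C\CCc1ccoc1)CC/C=C(\C)CC[C@@H](O)[C@]1(C)CCC(=O)O1 | target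

**Step count**
Total: 10 steps. Longest linear sequence: 6 steps (steps 1–4, 9, 10; the chain branch, steps 5–8, 9, 10, is equally long).

**Steps most likely to fail**

1. Step 2 (Proposed new method). The cascade may stop before the acyl transfer through protonation of the carbanion, the radical may be reduced before it adds, hydrogen-atom transfer to the enol carbonate may be slow, or facial selectivity of the radical addition may be low. The fallback is a polar, chelation-controlled construction with known chemistry that sets out from 1 and returns at 8.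
   - O-Benzylation of 1 (NaH, BnBr, THF) should give (S)-3-(benzyloxy)but-1-yne F1.
   - Gold-catalysed Markovnikov hydration (Ph3PAuNTf2 cat., aq. dioxane) should give (S)-3-(benzyloxy)butan-2-one F2.
   - Addition of [2-(1,3-dioxolan-2-yl)ethyl]magnesium bromide in THF at −78 °C through the five-membered magnesium chelate should give (2S,3S)-2-(benzyloxy)-5-(1,3-dioxolan-2-yl)-3-methylpentan-3-ol F3. The nucleophile enters anti to the methyl group of the stereocentre, the same sense as the radical addition.
   - Jones reagent (CrO3, H2SO4, acetone) should hydrolyse the acetal and oxidize the lactol to (S)-5-[(S)-1-(benzyloxy)ethyl]-5-methyldihydrofuran-2(3H)-one F4.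
   - Hydrogenolysis (H2, Pd/C, palladium on carbon, EtOAc) then gives 8.

2. Step 9. Proton exchange between the enolate and the alkylated ketone or the lactone may cause over-alkylation, and O-alkylation or acyl migration to the enolate oxygen may compete. The fallback replaces the basic enolate by a neutral palladium-catalysed allylation; it sets out from 9 and 15 and returns at 18.
   - Soft enolization of 9 (TMSOTf, Et3N, CH2Cl2, 0 °C) should give (S)-5-methyl-5-[1-(trimethylsilyloxy)ethenyl]dihydrofuran-2(3H)-one F5.
   - Alcohol 15 with methyl chloroformate and pyridine should give (2E,6E)-9-(furan-3-yl)-2,6-dimethylnona-2,6-dien-1-yl methyl carbonate F6.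
   - Tsuji–Trost allylation of F5 with F6 (Pd2(dba)3, dppe, THF, zerovalent palladium) should join them at the unsubstituted terminus of the allyl complex and give 18.

3. Step 10. Catalyst control may fail to override the Felkin preference imposed by the α-oxygen, giving poor facial selectivity. The fallback uses substrate chelation on the opened hydroxy ketone; it sets out from 18 and returns at 19.
   - Saponification of the lactone (LiOH, aq. THF, 0 °C) should give the open tertiary α-hydroxy ketone, lithium (4S,8E,12E)-15-(furan-3-yl)-4-hydroxy-4,8,12-trimethyl-5-oxopentadeca-8,12-dienoate F7.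
   - Reduction with Zn(BH4)2 (Et2O–THF, −20 °C), with zinc bridging the tertiary hydroxyl and the ketone oxygen and hydride entering past the methyl group and not past the propanoate arm, should give after acidification (4S,5R,8E,12E)-15-(furan-3-yl)-4,5-dihydroxy-4,8,12-trimethylpentadeca-8,12-dienoic acid F8.
   - F8 should close to the five-membered lactone with a trace of acid (PPTS, CH2Cl2), which is 19.

Further compounds
F1 | step 2 | (S)-3-(benzyloxy)but-1-yne | C[C@H](OCc1ccccc1)C#C
F2 | step 2 | (S)-3-(benzyloxy)butan-2-one | C[C@H](OCc1ccccc1)C(C)=O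
F3 | step 2 | (2S,3S)-2-(benzyloxy)-5-(1,3-dioxolan-2-yl)-3-methylpentan-3-ol | C[C@H](OCc1ccccc1)[C@@](C)(O)CCC1OCCO1
F4 | step 2 | (S)-5-[(S)-1-(benzyloxy)ethyl]-5-methyldihydrofuran-2(3H)-one | C[C@H](OCc1ccccc1)[C@]1(C)CCC(=O)O1
F5 | step 9 | (S)-5-methyl-5-[1-(trimethylsilyloxy)ethenyl]dihydrofuran-2(3H)-one | C=C(O[Si](C)(C)C)[C@]1(C)CCC(=O)O1
F6 | step 9 | (2E,6E)-9-(furan-3-yl)-2,6-dimethylnona-2,6-dien-1-yl methyl carbonate | COC(=O)OC/C(C)=C/CC/C(C)=C/CCc1ccoc1
F7 | step 10 | lithium (4S,8E,12E)-15-(furan-3-yl)-4-hydroxy-4,8,12-trimethyl-5-oxopentadeca-8,12-dienoate | C/C(=C\CCc1ccoc1)CC/C=C(\C)CCC(=O)[C@@](C)(O)CCC(=O)[O-].[Li+]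
F8 | step 10 | (4S,5R,8E,12E)-15-(furan-3-yl)-4,5-dihydroxy-4,8,12-trimethylpentadeca-8,12-dienoic acid | C/C(=C\CCc1ccoc1)CC/C=C(\C)CC[C@@H](O)[C@@](C)(O)CCC(=O)O
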